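## Structural features

Curlignan is a 2-aryl-2,3-dihydrobenzofuran: a benzene ring (ring A) is fused through C3a and C7a to a five-membered ring O1–C2–C3, C2 carries a 4-hydroxy-3-methoxyphenyl group (ring B) and C3 a hydroxymethyl group. Ring A holds a methyl ester at C5 and a methoxy group at C7. The two stereocentres, C2 (S) and C3 (R), are adjacent and trans across the ring; C2 is at once the carbon next to the ring oxygen and a benzylic ether of an electron-rich arene. The fragile points are the C2–O1 bond (open to acid ionisation, to hydrogenolysis and, once the para phenol is free, to base by way of a quinone methide), the free phenol, and the methyl ester, which has to survive every base and hydride used. The real difficulty is not the carbon skeleton but fixing two contiguous centres in absolute terms and then closing the heterocycle without disturbing them. The key step exploits the fact that C7a, the ring-A carbon bonded to O1, stands para to the C5 ester: a fluorine on C7a can be displaced by an oxygen on C2, so the O1–C7a bond can be made last, on an open chain that already holds both centres. In that chain the syn arrangement equals the trans ring, because the oxygen on C2 and ring A on C3 become ring bonds and push the aryl and CH2O groups to opposite faces.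

## Logic of the disconnections

**18 ⇒ 17 ⇒ 16.** Only oxygen–protecting-group bonds are cut: the aryl O–benzyl bond (18 ⇒ 17) and the primary O–trityl bond (17 ⇒ 16). They are cut here because a free ring-B phenol would, under base, open C2–O1 through a quinone methide, and a free primary alcohol would compete in the ring closure. The gain is a closure substrate with one nucleophilic site. The forward demand is that both removals spare the C2–O1 benzylic ether and the ester, hence brief catalytic acid in methanol for trityl and neutral hydrogenolysis for benzyl.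

**16 ⇒ 14.** The O1–C7a bond is cut with the electrons left on oxygen: C2 keeps a secondary hydroxyl and C7a receives fluorine (14, reacting as its alkoxide 15). The cut is placed here because C7a is the one ring-A position at which addition–elimination is supported by the para ester, and because neither C2 nor C3 takes part. The gain is that the bicyclic, stereodefined core becomes an open-chain syn 1,3-diol derivative, a standard aldol retron. The demands are that 14 is the (1S,2R) syn isomer, that the primary hydroxyl carries a group that cannot migrate under base, and that no hydrogen stands ortho to fluorine.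

**14 ⇒ 13 ⇒ 12.** The trityl ether is removed (14 ⇒ 13) and the CH2OH carbon is raised to the acyl level bound to the auxiliary (13 ⇒ 12); no skeletal bond is cut. The reason is that 12 is the direct product of an auxiliary-controlled aldol reaction. The gain is access to both centres in one known step. The demands are a tritylation selective for the primary hydroxyl and a hydride reduction that cleaves the imide but not the benzoate ester of the same molecule. The reduction is placed before the ring closure because it removes the acidity of the centre flanked by aryl and acyl.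

**12 ⇒ 9 + 10.** The C2–C3 bond (benzofuran numbering) is cut, giving 9 (reacting as its enolate 11) and 10. This is the only point where fragments of similar size are joined, and both stereocentres arise there together. The gain is two aryl building blocks with no stereocentre in their carbon skeletons. The demand is a Z-enolate in a closed transition state for the syn adduct, and the (S)-configured auxiliary for the (2S,3S) enantiomer; on reduction the label of the ring-A-bearing carbon becomes R by a change of priorities only.

**9 ⇒ 6 + 7.** The N–acyl bond is cut. The auxiliary is a temporary carrier of chirality attached at the acid function. The gain is an achiral acid 6 and a bought auxiliary 7. The demand is an acylation without strong base, since 6 has a methyl ester and an acidic benzylic CH2, hence the mixed anhydride 8.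

**6 ⇒ 5 ⇒ 4.** The carboxyl carbon of 6 is traced to the inner alkene carbon of an allyl group (5), and the C–F bond to a phenolic C–O bond (4). The reason is that an allyl group ortho to a phenol is the mark of a Claisen rearrangement, and the directing oxygen sits on the carbon that must carry the leaving group. The gain is a simple allyl phenol. The demands are a deoxyfluorination that tolerates two ortho substituents, and its placement before the oxidative cleavage, because a free phenol would not survive the oxidant.

**4 ⇒ 3 ⇒ 1 + 2.** The aryl–allyl C–C bond is cut by a retro-Claisen step (4 ⇒ 3) and the O–allyl bond by a retro-etherification (3 ⇒ 1 + 2). The reason is that 1 already holds the ester, the methoxy group and the oxygen in the right places. The gain is two bulk chemicals. The demand is only heat, since 3 has a single free position ortho to the ether oxygen.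

## Other disconnections considered

**Alternative 1:** The cut goes through ring A: C3a–C4 and C7a–C7 are broken and the benzene ring is taken apart into a pyrone and a lactone enol derivative. Forward, the silyl ketene acetal A3 of the trans-lactone A2 would add as an electron-rich dienophile to methyl 3-bromocoumalate A4. Its nucleophilic carbon bonds to C6 of the pyrone and its acetal carbon to C3; the bridged adduct would expel CO2 and aromatise by loss of the silyloxy group to give A1.
- In its favour: the union is convergent, the ester arrives in place, the polarity of the partners fixes the regiochemistry, and the stereocentres of A2 are not touched.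
- Equal or better: it needs no aryl fluoride, so the least secure step of the chosen plan (phenol to fluoride) disappears; it is also more convergent.
- Against it: the carbon that becomes C7a bears two oxygen leaving groups, the silyloxy group and O1, and aromatisation by loss of O1 would open the ring that must be kept. C7 emerges as a bromide, so a copper-mediated methoxylation has to follow. An enantiopure A2 costs about as many steps as the aldol sequence.
- Comparison: on mechanism the chosen closure is more predictable (one nucleophile, one leaving group). On stereochemistry the two are equal, since both key steps carry pre-set centres. On step count the alternative is no shorter once the bromide exchange and the route to A2 are included.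

**Alternative 2:** The cut is C3–C3a, read as the result of a 1,2-aryl shift, so that A5 is traced to the six-membered (2S)-flavanone A6. Forward, PhI(OAc)2 and H2SO4 in trimethyl orthoformate would ketalise A6, place hypervalent iodine on C3 and let ring A migrate from the ketal carbon to C3, the ketal carbon ending as the methyl ester of A5.
- In its favour: A6 is a short condensation–cyclisation away from simple aromatic ketone and aldehyde building blocks (10 among them), and the whole skeleton is then present.
- Equal or better: it is the shorter plan on step count; on relative configuration it is the equal, because the shift is stereospecific and should give the trans ring directly.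
- Against it: the absolute configuration depends on an enantiopure flavanone, a class that racemises by reversible opening of the pyranone ring, and the step runs in strong acid. An electron-rich ring B can be expected to compete as the migrating group, and dehydrogenation of the heterocycle is a further loss. The oxidant meets an electron-rich benzyloxy-methoxy arene. The oxidation pattern is inverted, so the C3 ester must be reduced and the C5 bromide carbonylated afterwards.
- Comparison: the chosen plan is longer but sets the absolute configuration in a step of predictable sense and carries ring A in its final oxidation state.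

**Alternative 3:** The cut is at C3: its C–H bond and, after oxidation, the C–O bond of the hydroxymethyl group are traced to a 1,1-disubstituted alkene, with silicon tethered to the C2 oxygen delivering hydrogen. Forward, the dimethylsilyl ether A8 would cyclise under a zerovalent platinum catalyst such as Pt2[(CH2=CHSiMe2)2O]3 by 5-endo hydrosilylation to the oxasilolane A7. Tamao–Fleming oxidation (H2O2, KF, KHCO3) would give the syn-diol A9, and the dihydrofuran would be closed between the unmasked ring-A phenol and C2.
- Equal or better: chirality is needed at one carbinol centre only and can come from a catalytic ketone reduction, not a stoichiometric auxiliary; ring A carries its C7a oxygen from the start, so no fluorination is needed.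
- Against it: the facial selectivity of hydrogen delivery to an alkene flanked by two aryl groups is not secured by close analogy, and isomerisation or plain reduction of the styrene-type alkene may compete. A9 is syn, so a closure at C2 with inversion would give the cis ring; the closure must therefore pass through a benzylic cation under thermodynamic control, which ionises and re-forms the very centre used for the relay. The sequence (enantioselective access to the alcohol, silylation, hydrosilylation, oxidation, unmasking, cyclisation, deprotection) is longer.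
- Comparison: in the chosen plan both centres come from one step and the closure breaks no bond to either, which is mechanistically cleaner; the catalytic use of chirality remains the alternative's real advantage.

Key step: step 9

Remark on the chemistry: the target SMILES is read as the (2S,3R) isomer with aryl and hydroxymethyl trans; reagents without a number (PhenoFluor, Bu2BOTf, KN(SiMe3)2, trityl chloride) are bought.

## Route

Step 1
Reactants: 1 methyl vanillate (methyl 4-hydroxy-3-methoxybenzoate); 2 allyl bromide (3-bromoprop-1-ene)
Product: 3 methyl 4-(allyloxy)-3-methoxybenzoate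
Conditions: K2CO3, acetone, reflux
Reagents that add atoms: none
Why: Williamson ether synthesis: the phenoxide of 1 displaces bromide from the unhindered allylic halide 2 in an SN2 reaction, and the ester is inert to K2CO3 in acetone.

Step 2
Reactants: 3 methyl 4-(allyloxy)-3-methoxybenzoate
Product: 4 methyl 3-allyl-4-hydroxy-5-methoxybenzoate
Conditions: N,N-diethylaniline, 200 °C
Reagents that add atoms: none
Why: Aromatic Claisen rearrangement: the [3,3]-sigmatropic shift can only end at the one unsubstituted carbon ortho to the ether oxygen, and tautomerisation restores the phenol, so the allyl group arrives where the C3 side chain must sit.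

Step 3
Reactants: 4 methyl 3-allyl-4-hydroxy-5-methoxybenzoate
Product: 5 methyl 3-allyl-4-fluoro-5-methoxybenzoate
Conditions: PhenoFluor, CsF, toluene, 110 °C
Reagents that add atoms: PhenoFluor (1,3-bis(2,6-diisopropylphenyl)-2,2-difluoro-2,3-dihydro-1H-imidazole), FC1(F)N(c2c(C(C)C)cccc2C(C)C)C=CN1c1c(C(C)C)cccc1C(C)C; caesium fluoride (fluoride pool shared with the reagent), [Cs+].[F-]
Why: Phenol deoxyfluorination: the reagent turns the phenolic oxygen into a uronium-type leaving group and fluoride replaces it at the same carbon in a concerted ipso substitution, which is favoured on electron-poor rings such as this para-ester phenol; the allyl group, the ester and the methyl ether do not react.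

Step 4
Reactants: 5 methyl 3-allyl-4-fluoro-5-methoxybenzoate
Product: 6 [2-fluoro-3-methoxy-5-(methoxycarbonyl)phenyl]acetic acid
Conditions: RuCl3·xH2O (cat.), NaIO4, MeCN/EtOAc/H2O, 0 °C to rt
Reagents that add atoms: sodium periodate (terminal oxidant, oxygen relayed through RuO4), [Na+].[O-]I(=O)(=O)=O; water, O
Why: Oxidative alkene cleavage by catalytic RuO4 formed from RuCl3 and NaIO4: the terminal alkene is cut, the inner carbon is taken to the carboxylic acid and the outer carbon leaves as CO2; the ring, deactivated by ester and fluorine, should resist the oxidant over the short reaction time.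

Step 5
Reactants: 6 [2-fluoro-3-methoxy-5-(methoxycarbonyl)phenyl]acetic acid; 7 (S)-4-benzyl-2-oxazolidinone
Product: 9 methyl 3-{2-[(4S)-4-benzyl-2-oxo-1,3-oxazolidin-3-yl]-2-oxoethyl}-4-fluoro-5-methoxybenzoate, via mixed pivalic anhydride 8 (not isolated)
Conditions: PivCl, Et3N, THF, −20 °C; then 7, LiCl, −20 °C to rt
Reagents that add atoms: none
Why: N-Acylation through a mixed anhydride: pivaloyl chloride activates 6 as 8, whose less hindered arylacetyl carbonyl is attacked by the oxazolidinone 7 activated by LiCl and Et3N; no strong base is used, so the benzoate ester and the acidic benzylic CH2 are safe.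

Step 6
Reactants: 9 methyl 3-{2-[(4S)-4-benzyl-2-oxo-1,3-oxazolidin-3-yl]-2-oxoethyl}-4-fluoro-5-methoxybenzoate; 10 4-benzyloxy-3-methoxybenzaldehyde (O-benzylvanillin)
Product: 12 methyl 3-[(2S,3S)-1-[(4S)-4-benzyl-2-oxo-1,3-oxazolidin-3-yl]-3-[4-(benzyloxy)-3-methoxyphenyl]-3-hydroxy-1-oxopropan-2-yl]-4-fluoro-5-methoxybenzoate, via dibutylboron Z-enolate 11 (not isolated)
Conditions: Bu2BOTf, iPr2NEt, CH2Cl2, −78 to 0 °C; then 10, −78 to 0 °C; pH 7 buffer, MeOH, H2O2, 0 °C
Reagents that add atoms: none
Why: Evans syn-aldol: soft enolisation gives the Z-boron enolate 11, which adds to 10 through a closed chair transition state with the oxazolidinone carbonyl turned away from boron and the aldehyde on the enolate face opposite the C4 benzyl group; this sets both stereocentres at once as the (2S,3S) syn adduct, and the oxidative work-up only removes boron.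

Step 7
Reactants: 12 methyl 3-[(2S,3S)-1-[(4S)-4-benzyl-2-oxo-1,3-oxazolidin-3-yl]-3-[4-(benzyloxy)-3-methoxyphenyl]-3-hydroxy-1-oxopropan-2-yl]-4-fluoro-5-methoxybenzoate
Product: 13 methyl 3-[(1S,2R)-1-[4-(benzyloxy)-3-methoxyphenyl]-1,3-dihydroxypropan-2-yl]-4-fluoro-5-methoxybenzoate
Conditions: LiBH4, MeOH (1 equiv), THF, 0 °C
Reagents that add atoms: none
Why: Reductive cleavage of the imide: hydride adds to the activated exocyclic imide carbonyl much faster than to the conjugated methyl benzoate at 0 °C, releasing 7 and the primary alcohol; no bond to a stereocentre is broken, and the label of the ring-A-bearing carbon changes from S to R only because the reduced carbon drops in priority.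

Step 8
Reactants: 13 methyl 3-[(1S,2R)-1-[4-(benzyloxy)-3-methoxyphenyl]-1,3-dihydroxypropan-2-yl]-4-fluoro-5-methoxybenzoate
Product: 14 methyl 3-[(1S,2R)-1-[4-(benzyloxy)-3-methoxyphenyl]-1-hydroxy-3-(trityloxy)propan-2-yl]-4-fluoro-5-methoxybenzoate
Conditions: TrCl, Et3N, DMAP (cat.), CH2Cl2, rt
Reagents that add atoms: trityl chloride, ClC(c1ccccc1)(c1ccccc1)c1ccccc1
Why: Selective tritylation: the bulky trityl electrophile reacts with the primary hydroxyl and leaves the hindered secondary benzylic hydroxyl free; the ether cannot migrate under base, which the next step requires.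

Step 9
Reactants: 14 methyl 3-[(1S,2R)-1-[4-(benzyloxy)-3-methoxyphenyl]-1-hydroxy-3-(trityloxy)propan-2-yl]-4-fluoro-5-methoxybenzoate
Product: 16 methyl (2S,3R)-2-[4-(benzyloxy)-3-methoxyphenyl]-7-methoxy-3-[(trityloxy)methyl]-2,3-dihydro-1-benzofuran-5-carboxylate, via potassium alkoxide 15 (not isolated)
Conditions: KN(SiMe3)2, THF (0.02 M), 0 °C to rt
Reagents that add atoms: none
Why: Intramolecular nucleophilic aromatic substitution, the closest known type being SNAr etherification of ester-activated aryl fluorides by alkoxides. KN(SiMe3)2 deprotonates the only acidic group, the secondary hydroxyl, to give 15; the alkoxide oxygen adds to C7a, the charge of the Meisenheimer-type adduct is spread over C7, C5 and C3a and onto the carbonyl oxygen of the para ester, and loss of fluoride restores the aromatic ring. Counted on the C7a=C7 bond the dihydrofuran closes in a 5-exo-trig sense, an easy closure because nucleophile and C–F carbon are held 1,5 on an ortho-substituted benzylic chain. No stereocentre is made: the bonds at C2 and C3 are untouched, so the (1S,2R) syn arrangement of 14 reappears as the (2S,3R) trans ring of 16. The selectivity needed between the two hydroxyl groups, each of which could close a five-membered ring, is secured by the trityl ether on the primary one. Selectivity against intermolecular attack on the methyl ester is secured by the intramolecular nature of the closure, by dilution and by the non-nucleophilic base. Fluoride is the leaving group of choice because the rate-limiting addition is fastest at a C–F carbon, and with no hydrogen ortho to fluorine an aryne pathway is excluded. The benzyl ether keeps ring B from forming a phenoxide that could open C2–O1 through a quinone methide.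

Step 10
Reactants: 16 methyl (2S,3R)-2-[4-(benzyloxy)-3-methoxyphenyl]-7-methoxy-3-[(trityloxy)methyl]-2,3-dihydro-1-benzofuran-5-carboxylate
Product: 17 methyl (2S,3R)-2-[4-(benzyloxy)-3-methoxyphenyl]-3-(hydroxymethyl)-7-methoxy-2,3-dihydro-1-benzofuran-5-carboxylate
Conditions: TsOH·H2O (cat.), MeOH/CH2Cl2, rt
Reagents that add atoms: none
Why: Acid-catalysed solvolysis of the trityl ether: protonation releases the stabilised trityl cation, which methanol traps; the methyl ester is unchanged in methanol, and catalytic acid at room temperature should be too mild to ionise the C2–O1 benzylic ether.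

Step 11
Reactants: 17 methyl (2S,3R)-2-[4-(benzyloxy)-3-methoxyphenyl]-3-(hydroxymethyl)-7-methoxy-2,3-dihydro-1-benzofuran-5-carboxylate
Product: 18 curlignan, methyl (2S,3R)-2-(4-hydroxy-3-methoxyphenyl)-3-(hydroxymethyl)-7-methoxy-2,3-dihydro-1-benzofuran-5-carboxylate
Conditions: H2 (1 atm), Pd/C, EtOAc, rt
Reagents that add atoms: none
Why: Hydrogenolysis of the aryl benzyl ether on Pd/C under neutral conditions; this C–O bond should be cleaved well before the cyclic benzylic C2–O1 bond, so the reaction is stopped once 17 is consumed, and neither stereocentre is involved.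

## Compound list

1 | methyl vanillate (methyl 4-hydroxy-3-methoxybenzoate) | COC(=O)c1ccc(O)c(OC)c1 | starting material
2 | allyl bromide | C=CCBr | starting material
3 | methyl 4-(allyloxy)-3-methoxybenzoate | COC(=O)c1ccc(OCC=C)c(OC)c1 | intermediate
4 | methyl 3-allyl-4-hydroxy-5-methoxybenzoate | COC(=O)c1cc(CC=C)c(O)c(OC)c1 | intermediate
5 | methyl 3-allyl-4-fluoro-5-methoxybenzoate | COC(=O)c1cc(CC=C)c(F)c(OC)c1 | intermediate
6 | [2-fluoro-3-methoxy-5-(methoxycarbonyl)phenyl]acetic acid | COC(=O)c1cc(CC(=O)O)c(F)c(OC)c1 | intermediate
7 | (S)-4-benzyl-2-oxazolidinone | O=C1N[C@@H](Cc2ccccc2)CO1 | starting material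
8 | mixed anhydride of 6 with pivalic acid | COC(=O)c1cc(CC(=O)OC(=O)C(C)(C)C)c(F)c(OC)c1 | intermediate (not isolated)
9 | methyl 3-{2-[(4S)-4-benzyl-2-oxo-1,3-oxazolidin-3-yl]-2-oxoethyl}-4-fluoro-5-methoxybenzoate | COC(=O)c1cc(CC(=O)N2[C@@H](Cc3ccccc3)COC2=O)c(F)c(OC)c1 | intermediate
10 | 4-benzyloxy-3-methoxybenzaldehyde (O-benzylvanillin) | COc1cc(C=O)ccc1OCc1ccccc1 | starting material
11 | dibutylboron (Z)-enolate of 9 (aryl cis to O–B) | CCCCB(CCCC)O/C(=C\c1cc(C(=O)OC)cc(OC)c1F)N1[C@@H](Cc2ccccc2)COC1=O | intermediate (not isolated)
12 | methyl 3-[(2S,3S)-1-[(4S)-4-benzyl-2-oxo-1,3-oxazolidin-3-yl]-3-[4-(benzyloxy)-3-methoxyphenyl]-3-hydroxy-1-oxopropan-2-yl]-4-fluoro-5-methoxybenzoate (syn aldol adduct) | COC(=O)c1cc(OC)c(F)c(c1)[C@H](C(=O)N1[C@@H](Cc2ccccc2)COC1=O)[C@@H](c1ccc(OCc2ccccc2)c(OC)c1)O | intermediate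
13 | methyl 3-[(1S,2R)-1-[4-(benzyloxy)-3-methoxyphenyl]-1,3-dihydroxypropan-2-yl]-4-fluoro-5-methoxybenzoate (syn diol) | COC(=O)c1cc(OC)c(F)c(c1)[C@H](CO)[C@@H](c1ccc(OCc2ccccc2)c(OC)c1)O | intermediate
14 | methyl 3-[(1S,2R)-1-[4-(benzyloxy)-3-methoxyphenyl]-1-hydroxy-3-(trityloxy)propan-2-yl]-4-fluoro-5-methoxybenzoate (syn; precursor of the key step) | COC(=O)c1cc(OC)c(F)c(c1)[C@H](COC(c2ccccc2)(c2ccccc2)c2ccccc2)[C@@H](c1ccc(OCc3ccccc3)c(OC)c1)O | intermediate
15 | potassium alkoxide of 14 | COC(=O)c1cc(OC)c(F)c(c1)[C@H](COC(c2ccccc2)(c2ccccc2)c2ccccc2)[C@@H](c1ccc(OCc3ccccc3)c(OC)c1)[O-].[K+] | intermediate (not isolated)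
16 | methyl (2S,3R)-2-[4-(benzyloxy)-3-methoxyphenyl]-7-methoxy-3-[(trityloxy)methyl]-2,3-dihydro-1-benzofuran-5-carboxylate (trans; product of the key step) | COC(=O)c1cc(OC)c2c(c1)[C@H](COC(c1ccccc1)(c1ccccc1)c1ccccc1)[C@@H](c1ccc(OCc3ccccc3)c(OC)c1)O2 | intermediate
17 | methyl (2S,3R)-2-[4-(benzyloxy)-3-methoxyphenyl]-3-(hydroxymethyl)-7-methoxy-2,3-dihydro-1-benzofuran-5-carboxylate (trans) | COC(=O)c1cc(OC)c2c(c1)[C@H](CO)[C@@H](c1ccc(OCc3ccccc3)c(OC)c1)O2 | intermediate
18 | curlignan, methyl (2S,3R)-2-(4-hydroxy-3-methoxyphenyl)-3-(hydroxymethyl)-7-methoxy-2,3-dihydro-1-benzofuran-5-carboxylate (trans) | COC(=O)c1cc(OC)c2c(c1)[C@H](CO)[C@@H](c1ccc(O)c(OC)c1)O2 | target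

## Step count and least certain steps

Total: 11 steps. Longest linear sequence: 11 steps (1 to 18); 7 and 10 enter as bought materials.

**Step 9 (key step).** The hindered secondary alkoxide must add to a ring activated by one ester only and slightly deactivated by the ortho methoxy donor. If the addition is slow, acyl transfer between alkoxide and methyl ester of different molecules (oligomerisation, release of methoxide and its own attack on the C–F carbon) may compete. The first adjustments are more dilution and a polar co-solvent. The fallback forms the other ring C–O bond, O1–C2, by acid-mediated closure of a phenol onto the benzylic carbon. It sets out from 4: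
- Benzylation (BnBr, K2CO3) gives methyl 3-allyl-4-(benzyloxy)-5-methoxybenzoate F1.
- Lemieux–von Rudloff cleavage (KMnO4 cat., NaIO4) gives [2-(benzyloxy)-3-methoxy-5-(methoxycarbonyl)phenyl]acetic acid F2.
- The operations of steps 5 to 7 with 7 and 10 give the imide methyl 3-{2-[(4S)-4-benzyl-2-oxo-1,3-oxazolidin-3-yl]-2-oxoethyl}-4-(benzyloxy)-5-methoxybenzoate F3, the syn aldol adduct methyl 3-[(2S,3S)-1-[(4S)-4-benzyl-2-oxo-1,3-oxazolidin-3-yl]-3-[4-(benzyloxy)-3-methoxyphenyl]-3-hydroxy-1-oxopropan-2-yl]-4-(benzyloxy)-5-methoxybenzoate F4 and the diol methyl 4-(benzyloxy)-3-[(1S,2R)-1-[4-(benzyloxy)-3-methoxyphenyl]-1,3-dihydroxypropan-2-yl]-5-methoxybenzoate F5.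
- Hydrogenolysis (H2, Pd/C) removes both benzyl ethers to give methyl 3-[(1S,2R)-1,3-dihydroxy-1-(4-hydroxy-3-methoxyphenyl)propan-2-yl]-4-hydroxy-5-methoxybenzoate F6.
- Catalytic TsOH in dilute MeCN ionises the para-hydroxybenzylic alcohol; the ortho phenol of ring A traps the cation, the trans ring is the thermodynamic product and C3 is untouched.

The fallback comes back to the route at 18.

**Step 3.** Both positions ortho to the phenolic oxygen are substituted, so the bulky uronium stage may form or collapse slowly and hydrolysis back to the phenol may win. The fallback sets out from 4. Triflation (Tf2O, pyridine) gives methyl 3-allyl-5-methoxy-4-{[(trifluoromethyl)sulfonyl]oxy}benzoate F7. Palladium-catalysed nucleophilic fluorination ([Pd(cinnamyl)Cl]2, tBuBrettPhos, CsF, toluene, 110 °C) then forms the C–F bond by reductive elimination from divalent palladium. That step is helped by ortho substituents and cannot give regioisomers here, since no hydrogen is ortho to the triflate. It comes back at 5.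

**Step 6.** A stabilised arylacetyl enolate and an electron-rich aldehyde make the addition easy to reverse, so the kinetic syn selectivity may erode, and the doubly activated α-carbon may epimerise during work-up. The fallback sets out from 6. Coupling with (S)-4-benzyl-1,3-thiazolidine-2-thione (EDC, DMAP) gives methyl 3-{2-[(4S)-4-benzyl-2-thioxo-1,3-thiazolidin-3-yl]-2-oxoethyl}-4-fluoro-5-methoxybenzoate F8. A titanium-mediated aldol with 10 (TiCl4, iPr2NEt, N-methyl-2-pyrrolidinone, CH2Cl2, −78 to 0 °C) should give the syn adduct of the same facial sense, methyl 3-[(2S,3S)-1-[(4S)-4-benzyl-2-thioxo-1,3-thiazolidin-3-yl]-3-[4-(benzyloxy)-3-methoxyphenyl]-3-hydroxy-1-oxopropan-2-yl]-4-fluoro-5-methoxybenzoate F9. The more labile auxiliary is then removed with NaBH4 at 0 °C, which also spares the benzoate. It comes back at 13.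

**Step 7.** The hydride may also attack the aromatic methyl ester (over-reduction), or the basic medium may trigger a retro-aldol before the imide is reduced. The fallback sets out from 12. LiOH and H2O2 (THF/H2O, 0 °C) cleave the imide to (2S,3S)-3-[4-(benzyloxy)-3-methoxyphenyl]-2-[2-fluoro-3-methoxy-5-(methoxycarbonyl)phenyl]-3-hydroxypropanoic acid F10, hydroperoxide attacking the exocyclic carbonyl far faster than the benzoate. BH3·SMe2 then reduces the free acid selectively beside the ester. It comes back at 13.

**Step 4.** RuO4 may over-oxidise the activated benzylic methylene (loss of a second carbon) or attack the methoxy-bearing ring. The fallback sets out from 5. Ozonolysis at −78 °C with Me2S work-up gives methyl 4-fluoro-3-methoxy-5-(2-oxoethyl)benzoate F11, and Pinnick oxidation (NaClO2, NaH2PO4, 2-methyl-2-butene) gives the acid. It comes back at 6.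

## Further compounds

F1 | step 9 | methyl 3-allyl-4-(benzyloxy)-5-methoxybenzoate | COC(=O)c1cc(CC=C)c(OCc2ccccc2)c(OC)c1
F2 | step 9 | [2-(benzyloxy)-3-methoxy-5-(methoxycarbonyl)phenyl]acetic acid | COC(=O)c1cc(CC(=O)O)c(OCc2ccccc2)c(OC)c1
F3 | step 9 | methyl 3-{2-[(4S)-4-benzyl-2-oxo-1,3-oxazolidin-3-yl]-2-oxoethyl}-4-(benzyloxy)-5-methoxybenzoate | COC(=O)c1cc(CC(=O)N2[C@@H](Cc3ccccc3)COC2=O)c(OCc2ccccc2)c(OC)c1
F4 | step 9 | methyl 3-[(2S,3S)-1-[(4S)-4-benzyl-2-oxo-1,3-oxazolidin-3-yl]-3-[4-(benzyloxy)-3-methoxyphenyl]-3-hydroxy-1-oxopropan-2-yl]-4-(benzyloxy)-5-methoxybenzoate | COC(=O)c1cc(OC)c(OCc2ccccc2)c(c1)[C@H](C(=O)N1[C@@H](Cc2ccccc2)COC1=O)[C@@H](c1ccc(OCc2ccccc2)c(OC)c1)O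
F5 | step 9 | methyl 4-(benzyloxy)-3-[(1S,2R)-1-[4-(benzyloxy)-3-methoxyphenyl]-1,3-dihydroxypropan-2-yl]-5-methoxybenzoate | COC(=O)c1cc(OC)c(OCc2ccccc2)c(c1)[C@H](CO)[C@@H](c1ccc(OCc2ccccc2)c(OC)c1)O
F6 | step 9 | methyl 3-[(1S,2R)-1,3-dihydroxy-1-(4-hydroxy-3-methoxyphenyl)propan-2-yl]-4-hydroxy-5-methoxybenzoate | COC(=O)c1cc(OC)c(O)c(c1)[C@H](CO)[C@@H](c1ccc(O)c(OC)c1)O
F7 | step 3 | methyl 3-allyl-5-methoxy-4-{[(trifluoromethyl)sulfonyl]oxy}benzoate | COC(=O)c1cc(CC=C)c(OS(=O)(=O)C(F)(F)F)c(OC)c1
F8 | step 6 | methyl 3-{2-[(4S)-4-benzyl-2-thioxo-1,3-thiazolidin-3-yl]-2-oxoethyl}-4-fluoro-5-methoxybenzoate | COC(=O)c1cc(CC(=O)N2[C@@H](Cc3ccccc3)CSC2=S)c(F)c(OC)c1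
F9 | step 6 | methyl 3-[(2S,3S)-1-[(4S)-4-benzyl-2-thioxo-1,3-thiazolidin-3-yl]-3-[4-(benzyloxy)-3-methoxyphenyl]-3-hydroxy-1-oxopropan-2-yl]-4-fluoro-5-methoxybenzoate | COC(=O)c1cc(OC)c(F)c(c1)[C@H](C(=O)N1[C@@H](Cc2ccccc2)CSC1=S)[C@@H](c1ccc(OCc2ccccc2)c(OC)c1)O
F10 | step 7 | (2S,3S)-3-[4-(benzyloxy)-3-methoxyphenyl]-2-[2-fluoro-3-methoxy-5-(methoxycarbonyl)phenyl]-3-hydroxypropanoic acid | COC(=O)c1cc(OC)c(F)c(c1)[C@H](C(=O)O)[C@@H](c1ccc(OCc2ccccc2)c(OC)c1)O
F11 | step 4 | methyl 4-fluoro-3-methoxy-5-(2-oxoethyl)benzoate | COC(=O)c1cc(CC=O)c(F)c(OC)c1
A1 | alternative 1 | methyl (2S,3R)-2-[4-(benzyloxy)-3-methoxyphenyl]-7-bromo-3-{[(tert-butyldimethylsilyl)oxy]methyl}-2,3-dihydro-1-benzofuran-5-carboxylate | COC(=O)c1cc(Br)c2c(c1)[C@H](CO[Si](C)(C)C(C)(C)C)[C@@H](c1ccc(OCc3ccccc3)c(OC)c1)O2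
A2 | alternative 1 | (4R,5S)-5-[4-(benzyloxy)-3-methoxyphenyl]-4-{[(tert-butyldimethylsilyl)oxy]methyl}oxolan-2-one | O=C1C[C@H](CO[Si](C)(C)C(C)(C)C)[C@@H](c2ccc(OCc3ccccc3)c(OC)c2)O1
A3 | alternative 1 | trimethylsilyl ketene acetal of A2, (2S,3R)-2-[4-(benzyloxy)-3-methoxyphenyl]-3-{[(tert-butyldimethylsilyl)oxy]methyl}-5-(trimethylsilyloxy)-2,3-dihydrofuran | C[Si](C)(C)OC1=C[C@H](CO[Si](C)(C)C(C)(C)C)[C@@H](c2ccc(OCc3ccccc3)c(OC)c2)O1
A4 | alternative 1 | methyl 3-bromocoumalate (methyl 3-bromo-2-oxo-2H-pyran-5-carboxylate) | COC(=O)C1=COC(=O)C(Br)=C1
A5 | alternative 2 | methyl (2S,3S)-2-[4-(benzyloxy)-3-methoxyphenyl]-5-bromo-7-methoxy-2,3-dihydro-1-benzofuran-3-carboxylate (trans) | Brc1cc(OC)c2c(c1)[C@H](C(=O)OC)[C@@H](c1ccc(OCc3ccccc3)c(OC)c1)O2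
A6 | alternative 2 | (2S)-2-[4-(benzyloxy)-3-methoxyphenyl]-6-bromo-8-methoxy-2,3-dihydro-4H-chromen-4-one | O=C1C[C@@H](c2ccc(OCc3ccccc3)c(OC)c2)Oc2c(OC)cc(Br)cc12
A7 | alternative 3 | methyl 3-[(4S,5S)-5-[4-(benzyloxy)-3-methoxyphenyl]-2,2-dimethyl-1,2-oxasilolan-4-yl]-5-methoxy-4-(methoxymethoxy)benzoate | COC(=O)c1cc(OC)c(OCOC)c(c1)[C@H](C4)[C@@H](c1ccc(OCc2ccccc2)c(OC)c1)O[Si]4(C)C
A8 | alternative 3 | methyl 3-[(3R)-3-[4-(benzyloxy)-3-methoxyphenyl]-3-[(dimethylsilyl)oxy]prop-1-en-2-yl]-5-methoxy-4-(methoxymethoxy)benzoate | COC(=O)c1cc(OC)c(OCOC)c(c1)C(=C)[C@@H](c1ccc(OCc2ccccc2)c(OC)c1)O[SiH](C)C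
A9 | alternative 3 | methyl 3-[(1S,2R)-1-[4-(benzyloxy)-3-methoxyphenyl]-1,3-dihydroxypropan-2-yl]-5-methoxy-4-(methoxymethoxy)benzoate (syn diol) | COC(=O)c1cc(OC)c(OCOC)c(c1)[C@H](CO)[C@@H](c1ccc(OCc2ccccc2)c(OC)c1)O
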